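Two questions stand over these flasks, a row of shares and its shape, and one decision hangs on them: must the next run hold reagent back to protect the share?

    reagent + left-handed substrate → left-handed product (k1 = 0.028 M⁻¹ h⁻¹)
    reagent + right-handed substrate → right-handed product (k2 = 0.0031 M⁻¹ h⁻¹)
    left-handed substrate ⇌ right-handed substrate (k3 = 0.025 h⁻¹)
    2 reagent → homo dimer (k4 = 0.031 M⁻¹ h⁻¹)
    reagent ⇌ dormant form (K5 = 0.33, k5 = 0.026 h⁻¹)

| flask | left-handed substrate | reagent | right-handed substrate | time |
|---|---|---|---|---|
| Friday's | 0.40 M | 0.200 equiv | 0.40 M | 6.0 d |
| Monday's | 0.40 M | 0.600 equiv | 0.40 M | 6.0 d |
| Saturday's | 0.40 M | 2.00 equiv | 0.40 M | 6.0 d |
| Wednesday's | 0.40 M | 6.00 equiv | 0.40 M | 6.0 d |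

- reagent is single-handed; left-handed substrate and right-handed substrate are mirror images of each other, charged as a racemate, each of them at the stated concentration
- a doubled species enters its step squared and goes two at a time
- "hardly changes" means that all values lie within two and a half points (for a concentration: within two and a half percent of the largest)
- run time (Friday's): 6.0 d
- the handed part of reagent does not stay in what it makes, so the products of the two hands are mirror images too

- share of left-handed product in all that became left-handed product or right-handed product for Friday's, Monday's, Saturday's, Wednesday's, in this order
- the course of these numbers from the first flask to the last (falls, then rises / rises all the way / rises, then falls / hardly changes / falls all the way)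

While the two substrates stand equal, the share of left-handed product is the first capture constant over the sum of both capture constants, which gives 90.0% from a selectivity factor of 9.03. Left-handed substrate is captured faster than right-handed substrate, so it lags, and this share is the ceiling of this dynamic kinetic resolution. The largest charge of reagent, Wednesday's, tests how far the share sags. There the reagent goes to homo dimer at 0.149 h⁻¹ at the start and to substrate at 0.0124 h⁻¹. I therefore count Wednesday's run as 21.4 first half-lives of dimerisation, set the dormant form aside, and take the mean reagent over the run, ln(1+a)/a for a half-lives, as 14.5% of its charge.

Reagent pulls the hands apart at the difference of the capture constants times that mean reagent, and racemization closes the gap at its forward plus back constants. For Wednesday's the ratio of the two is 0.173. This is my lag number: the excess of right-handed over left-handed substrate, as a fraction of the left-handed. Multiplying the second capture constant by one plus this number gives Wednesday's share as 88.5%. By this reckoning the row falls by about 1.5 percentage points, less than the stated margin, so I commit to hardly changes and leave the reagent charge to be chosen on yield.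

The forecast gives 89.7%, 89%, 88.7% and 88.3%, hardly changes, on the ground that “racemization largely keeps refilling it”.

The flasks give 89.9%, 89.7%, 89.2% and 88.3%: hardly changes. In Wednesday's flask at 3.00 d, left-handed substrate stands at 27.9% of all substrate charged and right-handed substrate at 32.0%, an excess of 0.147 against my lag number of 0.173. Saturday's charge, put through the same count, has a lag number of 0.117, which makes its share 89.0%, and Saturday's flask holds 89.2%.

The constants were chosen freely, and the outcome is calculated.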